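**Retrosynthetic overview**

1. The strategy rests on the ester C(=O)–O bond that ties the outer phenolic oxygen of the 5-pentylpyrogallol ring to C1 of the 2-hydroxy-4-methoxy-6-propylbenzoate ring. The carboxyl carbon plus ring carbons C1–C6 (oxygen at C2 and C4, propyl at C6) are a folded 3,5,7-trioxodecanoyl chain, so ester and arene can both come from one acylketene.
2. Target 22 ⇐ ketal 21 (hydrogenolysis) ⇐ resorcylate 20 (4-O-methylation) ⇐ acylketene 17 (from diketo-dioxinone 8) + mono-free phenol 16: ester C–O bond first, then the arene C1–C6 bond by aldol aromatisation.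
3. 8 ⇐ dioxinone 1 by two chain-extending acylations (acetyl chloride 2, then Weinreb amide 6). 16 ⇐ 3,4,5-trimethoxybenzaldehyde 9 by Wittig olefination, hydrogenation, demethylation and diphenylmethylene ketalisation.
4. Ring order: the pentylpyrogallol ring is carried from a purchased arene, the benzodioxole ketal ring is closed in step 7, and the propylresorcylate ring is closed last, in step 8.

Key step: step 8

Remark on the chemistry: the poly-β-carbonyl compounds 4, 8 and 18 are written as keto forms although they should exist largely as enol tautomers, and alkene 12 is expected as an E/Z mixture, which is immaterial because it is hydrogenated.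

**Route**

Step 1
Reactants: 1 2,2,6-trimethyl-4H-1,3-dioxin-4-one; 2 acetyl chloride
Product: 4 2,2-dimethyl-6-(2-oxopropyl)-4H-1,3-dioxin-4-one, via dioxinone lithium dienolate 3 (not isolated)
Conditions: LiN(SiMe3)2 (2 equiv per AcCl), THF, −78 °C; then AcCl, −78 °C; aq HCl quench
Reagents that add atoms: none
Why: Kinetic deprotonation of the 6-methyl group gives the vinylogous ester dienolate, which should undergo Claisen-type C-acylation at its terminal carbon with the acid chloride, the extra equivalent of base absorbing the more acidic product.

Step 2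
Reactants: 5 butanoyl chloride
Product: 6 N-methoxy-N-methylbutanamide
Conditions: MeNHOMe·HCl, K2CO3, H2O–CH2Cl2, 0 °C to rt
Reagents that add atoms: N,O-dimethylhydroxylamine hydrochloride, CNOC.Cl
Why: Schotten–Baumann N-acylation of the liberated hydroxylamine by the acid chloride is a standard Weinreb amide formation.

Step 3
Reactants: 4 2,2-dimethyl-6-(2-oxopropyl)-4H-1,3-dioxin-4-one; 6 N-methoxy-N-methylbutanamide
Product: 8 6-(2,4-dioxoheptyl)-2,2-dimethyl-4H-1,3-dioxin-4-one, via keto-dioxinone dilithium dianion 7 (not isolated)
Conditions: LiN(iPr)2 (2.1 equiv), THF, −78 °C; then 6, −78 to −40 °C; aq HCl quench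
Reagents that add atoms: none
Why: In this Claisen-type acylation the dianion should react at its last-formed, most nucleophilic terminal carbon, and the chelated tetrahedral adduct of the Weinreb amide prevents over-addition until the quench.

Step 4
Reactants: 9 3,4,5-trimethoxybenzaldehyde; 10 butyltriphenylphosphonium bromide
Product: 12 1,2,3-trimethoxy-5-(pent-1-en-1-yl)benzene (E/Z mixture), via butylidenetriphenylphosphorane 11 (not isolated)
Conditions: KOtBu, THF, 0 °C; then 9, 0 °C to rt
Reagents that add atoms: none
Why: Wittig olefination of an aromatic aldehyde with a non-stabilised ylide is reliable, and the alkene geometry does not matter because the double bond is saturated next.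

Step 5
Reactants: 12 1,2,3-trimethoxy-5-(pent-1-en-1-yl)benzene
Product: 13 1,2,3-trimethoxy-5-pentylbenzene
Conditions: H2 (1 atm), 10% Pd/C, EtOAc, rt
Reagents that add atoms: none
Why: Heterogeneous catalytic hydrogenation of the styrenyl alkene should converge both isomers on the pentyl arene without touching the aryl methyl ethers.

Step 6
Reactants: 13 1,2,3-trimethoxy-5-pentylbenzene
Product: 14 5-pentylbenzene-1,2,3-triol
Conditions: BBr3 (4 equiv), CH2Cl2, −78 °C to rt; then H2O, under Ar
Reagents that add atoms: none
Why: Lewis acid-mediated cleavage of aryl methyl ethers by BBr3 (boron coordination to oxygen, bromide attack on methyl) should free all three phenols, and inert handling protects the oxidation-prone pyrogallol.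

Step 7
Reactants: 14 5-pentylbenzene-1,2,3-triol; 15 dichlorodiphenylmethane
Product: 16 6-pentyl-2,2-diphenyl-1,3-benzodioxol-4-ol
Conditions: Ph2CCl2 (1.1 equiv), Ph2O, 170 °C, Ar
Reagents that add atoms: none
Why: Thermal ketalisation by double substitution of the gem-dichloride can only bridge two adjacent hydroxyls into a five-membered benzodioxole, so the symmetric triol should give a single monoketal with one outer phenol left free.

Step 8
Reactants: 8 6-(2,4-dioxoheptyl)-2,2-dimethyl-4H-1,3-dioxin-4-one; 16 6-pentyl-2,2-diphenyl-1,3-benzodioxol-4-ol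
Product: 20 6-pentyl-2,2-diphenyl-1,3-benzodioxol-4-yl 2,4-dihydroxy-6-propylbenzoate, via acylketene 17 (not isolated), via triketo aryl ester 18 (not isolated), via cyclic aldol adduct 19 (not isolated)
Conditions: PhMe, 110 °C (16 in 1.5 equiv); then Et3N, 4 Å MS, rt; dilute aq HCl work-up
Reagents that add atoms: none
Why: Proposed new method: heating 8 should expel acetone by retro-hetero-Diels–Alder fragmentation to give acylketene 17, to which the one free phenol of 16 adds to form the aryl ester C–O bond of 18; Et3N then enolises the doubly activated C2 methylene, which adds to the C7 propyl ketone to give 19, and loss of water with tautomerisation delivers the arene. The closest known reaction type is the thermolysis of diketo-dioxinones in the presence of aliphatic alcohols followed by base-mediated aldol aromatisation to alkyl 6-alkyl-2,4-dihydroxybenzoates, together with the known capture of simple acylketenes by phenols to give aryl β-keto esters; new here is their combination, with a hindered ortho-oxygenated phenol as the trap and an aryl ester carried through the aromatisation. The one ring closed, the benzoate ring, forms by a 6-(enolendo)-exo-trig aldol that joins C2 to C7 of the decanoate chain, which is the C1–C6 bond of the arene. No stereocentre has to be controlled, since the two centres of 19 vanish on dehydration. The step needs C-cyclisation to win over attack of an enol oxygen on the ketene or on the aryl ester carbonyl (pyranone formation with release of 16); an excess of phenol in concentrated toluene favours intermolecular capture, and the higher acidity of the C2 methylene between ester and ketone under a mild non-nucleophilic amine in an aprotic medium favours the aldol path. The ketal of 16 leaves a single nucleophilic oxygen, so only one ester can form and no acyl shift to a neighbouring phenol is possible.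

Step 9
Reactants: 20 6-pentyl-2,2-diphenyl-1,3-benzodioxol-4-yl 2,4-dihydroxy-6-propylbenzoate
Product: 21 6-pentyl-2,2-diphenyl-1,3-benzodioxol-4-yl 2-hydroxy-4-methoxy-6-propylbenzoate
Conditions: MeI (1.1 equiv), K2CO3 (1.1 equiv), acetone, rt
Reagents that add atoms: iodomethane, CI
Why: In this Williamson-type O-alkylation the 2-hydroxyl is held in a hydrogen bond to the ester carbonyl and is much less acidic and nucleophilic, so one equivalent of mild base and MeI should methylate only the 4-hydroxyl.

Step 10
Reactants: 21 6-pentyl-2,2-diphenyl-1,3-benzodioxol-4-yl 2-hydroxy-4-methoxy-6-propylbenzoate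
Product: 22 Peruvinide C (2,3-dihydroxy-5-pentylphenyl 2-hydroxy-4-methoxy-6-propylbenzoate)
Conditions: H2 (1 atm), 10% Pd/C, THF–MeOH (4:1), rt; base-free work-up
Reagents that add atoms: none
Why: Catalytic hydrogenolysis of the two doubly benzylic C–O bonds of the diphenylmethylene ketal should release the catechol and diphenylmethane under neutral conditions that spare the aryl ester and the aryl methyl ether and do not promote acyl migration.

**Compound list**

1 | 2,2,6-trimethyl-4H-1,3-dioxin-4-one | CC1=CC(=O)OC(C)(C)O1 | starting material
2 | acetyl chloride | CC(Cl)=O | starting material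
3 | lithium dienolate of 1 (lithium 2,2-dimethyl-6-methylidene-6H-1,3-dioxin-4-olate) | [Li+].C=C1C=C([O-])OC(C)(C)O1 | intermediate
4 | 2,2-dimethyl-6-(2-oxopropyl)-4H-1,3-dioxin-4-one | CC(=O)CC1=CC(=O)OC(C)(C)O1 | intermediate
5 | butanoyl chloride | CCCC(Cl)=O | starting material
6 | N-methoxy-N-methylbutanamide | CCCC(=O)N(C)OC | intermediate
7 | dilithium dianion of 4 (bis-enolate, deprotonated at the ring-side methylene and the terminal methyl) | [Li+].[Li+].C=C([O-])C=C1C=C([O-])OC(C)(C)O1 | intermediate
8 | 6-(2,4-dioxoheptyl)-2,2-dimethyl-4H-1,3-dioxin-4-one | CCCC(=O)CC(=O)CC1=CC(=O)OC(C)(C)O1 | intermediate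
9 | 3,4,5-trimethoxybenzaldehyde | COc1cc(C=O)cc(OC)c1OC | starting material
10 | butyltriphenylphosphonium bromide | CCCC[P+](c1ccccc1)(c1ccccc1)c1ccccc1.[Br-] | starting material
11 | butylidenetriphenylphosphorane | CCCC=P(c1ccccc1)(c1ccccc1)c1ccccc1 | intermediate
12 | 1,2,3-trimethoxy-5-(pent-1-en-1-yl)benzene (E/Z mixture) | CCCC=Cc1cc(OC)c(OC)c(OC)c1 | intermediate
13 | 1,2,3-trimethoxy-5-pentylbenzene | CCCCCc1cc(OC)c(OC)c(OC)c1 | intermediate
14 | 5-pentylbenzene-1,2,3-triol | CCCCCc1cc(O)c(O)c(O)c1 | intermediate
15 | dichlorodiphenylmethane | ClC(Cl)(c1ccccc1)c1ccccc1 | starting material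
16 | 6-pentyl-2,2-diphenyl-1,3-benzodioxol-4-ol | CCCCCc1cc(O)c2OC(c3ccccc3)(c3ccccc3)Oc2c1 | intermediate
17 | acylketene dec-1-ene-1,3,5,7-tetrone | CCCC(=O)CC(=O)CC(=O)C=C=O | intermediate
18 | 6-pentyl-2,2-diphenyl-1,3-benzodioxol-4-yl 3,5,7-trioxodecanoate | CCCCCc1cc(OC(=O)CC(=O)CC(=O)CC(=O)CCC)c2OC(c3ccccc3)(c3ccccc3)Oc2c1 | intermediate
19 | 6-pentyl-2,2-diphenyl-1,3-benzodioxol-4-yl 2-hydroxy-4,6-dioxo-2-propylcyclohexane-1-carboxylate (transient diastereomer mixture) | CCCCCc1cc(OC(=O)C2C(=O)CC(=O)CC2(O)CCC)c2OC(c3ccccc3)(c3ccccc3)Oc2c1 | intermediate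
20 | 6-pentyl-2,2-diphenyl-1,3-benzodioxol-4-yl 2,4-dihydroxy-6-propylbenzoate | CCCCCc1cc2OC(c3ccccc3)(c3ccccc3)Oc2c(OC(=O)c2c(O)cc(O)cc2CCC)c1 | intermediate
21 | 6-pentyl-2,2-diphenyl-1,3-benzodioxol-4-yl 2-hydroxy-4-methoxy-6-propylbenzoate | CCCCCc1cc2OC(c3ccccc3)(c3ccccc3)Oc2c(OC(=O)c2c(O)cc(OC)cc2CCC)c1 | intermediate
22 | Peruvinide C (2,3-dihydroxy-5-pentylphenyl 2-hydroxy-4-methoxy-6-propylbenzoate) | CCCCCc1cc(O)c(O)c(OC(=O)c2c(O)cc(OC)cc2CCC)c1 | target

**Step count and risks**

Total step count: 10. Longest linear sequence: 7 steps (steps 4, 5, 6, 7, 8, 9, 10, from aldehyde 9).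

Steps most likely to fail:

1. Step 8 (proposed new method). Capture of the acylketene by the hindered, weakly nucleophilic phenol may be outrun by intramolecular O-cyclisation to a pyranone. Alternatively, the aryl triketo ester may expel the phenoxide under base instead of closing by aldol addition. The fallback sets out from compound 8 and builds the benzoic acid first by the known alkyl-ester version of the sequence, then makes the ester bond by classical depside coupling; it comes back to the route at compound 21. Compound 8 is heated in toluene with benzyl alcohol, so that acylketene 17 is trapped as benzyl 3,5,7-trioxodecanoate F1. K2CO3 in iPrOH closes this to benzyl 2-hydroxy-4,6-dioxo-2-propylcyclohexane-1-carboxylate F2, and acidification with HCl dehydrates it to benzyl 2,4-dihydroxy-6-propylbenzoate F3. Methylation of the unchelated hydroxyl (MeI, K2CO3, acetone) gives benzyl 2-hydroxy-4-methoxy-6-propylbenzoate F4. Hydrogenolysis of the benzyl ester (H2, Pd/C, EtOAc) gives 2-hydroxy-4-methoxy-6-propylbenzoic acid F5. The acid is condensed with phenol 16 by a carbodiimide (DCC, toluene, rt) to give compound 21.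

2. Step 3. Proton transfer from the enolisable amide to the dianion, or breakdown of the sensitive diketo-dioxinone during quench and isolation, may leave the acylation incomplete. The fallback sets out from compound 4 and replaces the Claisen acylation by an aldol addition followed by oxidation; it comes back at compound 8. Dianion 7 is added to butanal at −78 °C to give racemic 6-(4-hydroxy-2-oxoheptyl)-2,2-dimethyl-4H-1,3-dioxin-4-one F6, and the secondary alcohol is oxidised with Dess–Martin periodinane in CH2Cl2 to the β-diketone 8.

3. Step 10. Hydrogenolysis of the hindered ketal may stall, or the acyl group may migrate to the neighbouring phenol once it is unveiled, during reaction or purification. The fallback sets out from compound 21 and replaces reductive C–O cleavage by acid-catalysed hydrolysis of the ketal (AcOH–H2O, 90 °C), which proceeds through the diphenyl-stabilised oxocarbenium ion and releases benzophenone. The acidic medium suppresses acyl migration, and the fallback arrives directly at compound 22 without a new intermediate.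

Further compounds
F1 | step 8 | benzyl 3,5,7-trioxodecanoate | CCCC(=O)CC(=O)CC(=O)CC(=O)OCc1ccccc1
F2 | step 8 | benzyl 2-hydroxy-4,6-dioxo-2-propylcyclohexane-1-carboxylate (diastereomer mixture) | CCCC1(O)CC(=O)CC(=O)C1C(=O)OCc1ccccc1
F3 | step 8 | benzyl 2,4-dihydroxy-6-propylbenzoate | CCCc1cc(O)cc(O)c1C(=O)OCc1ccccc1
F4 | step 8 | benzyl 2-hydroxy-4-methoxy-6-propylbenzoate | CCCc1cc(OC)cc(O)c1C(=O)OCc1ccccc1
F5 | step 8 | 2-hydroxy-4-methoxy-6-propylbenzoic acid | CCCc1cc(OC)cc(O)c1C(=O)O
F6 | step 3 | 6-(4-hydroxy-2-oxoheptyl)-2,2-dimethyl-4H-1,3-dioxin-4-one (racemic) | CCCC(O)CC(=O)CC1=CC(=O)OC(C)(C)O1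
F0 | step 10 | none | none
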